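You can take the first step at once: substrate and open intermediate relax with a half-life of 2.07 s, far shorter than the run, so the open intermediate is there almost from the start.

    substrate ⇌ open intermediate (K1 = 5.2, k1 = 0.281 s⁻¹)
    fresh partner → second intermediate (k2 = 0.0714 s⁻¹)
    open intermediate + second intermediate → target (k3 = 0.00629 M⁻¹ s⁻¹)
    2 second intermediate → homo product (k4 = 0.00509 M⁻¹ s⁻¹)
    solid partner ⇌ fresh partner, rate k5*(cs5 - [fresh partner]) while solid is left; crystals form when [fresh partner] > cs5 (cs5 = 0.82 M, k5 = 0.0141 s⁻¹)

substrate 1.8 M; solid partner 1.50 equiv; time 80 s

- for a step with 2 of a species take k times the square, and two of it per event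
- as a solid, counted per litre of solution: solid partner
- at the start none of the solid partner is in solution
- run time (flask): 80 s

- the target standing at 80 s, as a percentage of the substrate charged
- the change that raises the amount of target at 80 s, in percent of the substrate charged most ("none" if none brings more than 2 percentage points) (alpha / zeta / none)
- amount of target at 80 s, in percent of the substrate charged, after alpha

So c(open intermediate) stands near 1.51 M, and the question is how quickly its partner arrives. Fresh partner dissolves and is drained by the second step. When the two balance, c(fresh partner) is 0.135 M. Call the feed the rate of making second intermediate at that balance: the two coefficients multiplied by the solubility and divided by their sum, 0.00966 M s⁻¹. Of these two steps, dissolution has the smaller coefficient, so it paces the feed. The feed can last the run, since it delivers 0.772 M, less than the substrate charge, and the solid charge is 1.50 equiv of that.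

The feed needs about 11.7 s to set in, leaving 68.3 s. Second intermediate passes into target at 0.00950 s⁻¹. As a first round, let it pile up undiminished: target comes to 0.214 M. Put that loss back in and the answer drops by 21.6 %, giving 9.31 %. I leave the homo product out of this.

Now compare the two neighbours. Doubling the solubility makes the feed 0.0193 M s⁻¹, twice the flask's. Doubling the coefficient gives 0.0166 M s⁻¹, because c(fresh partner) rises to 0.232 M and narrows the gap to solubility. So I expect the zeta flask to end higher, on the larger feed.

The forecast gives 8.9 % (8 % to 9.8 %), a little under my figure, with 14.5 % (13 % to 16 %) after alpha, and names zeta: “Doubling the solubility doubles the feed outright”.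

The flask gives 8.98 %, and zeta is best, gaining 7.5 percentage points against 6 points for alpha. Its c(fresh partner) reads 0.135 M at 80.0 s, beside the reckoned 0.135 M, with 70.6 % of the solid partner left, so this flask is still on its feed, with 76.2 % of the charge waiting as open intermediate. In the alpha flask the feed 0.0166 M s⁻¹ sets in after 10.0 s, and the same two rounds give 16.7 %, whereas that flask holds 15.0 %.

The constants used here are assumed; the rest is arithmetic.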